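**The questions.** 5 questions stood before me: which flask ends with most L, and how much L each of the 4 flasks holds.

| flask | E | Z | temperature | remark | time |
|---|---|---|---|---|---|
| autumn | 0.055 M | 0.028 M | 15 °C | run made earlier |  |
| winter | 0.055 M | 0.041 M | 45 °C | run made earlier |  |
| west | 0.055 M | 0.0550 M |  | at 70 °C until 2.5 min, from then on at 20 °C | 5.0 min |
| south-east | 0.055 M | 0.0550 M | 70 °C |  | 5.0 min |
| north-east | 0.055 M | 0.0550 M | 45 °C |  | 5.0 min |
| south | 0.055 M | 0.0550 M | 20 °C |  | 5.0 min |

- autumn (time / min: L / %, E / %): 15.0: 1, 103; 30.0: 2, 97; 50.0: 4, 96; 60.0: 10, 93; 80.0: 9, 92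
- winter (time / min: L / %, E / %): 3.00: 3, 94; 6.00: 11, 89; 10.0: 20, 86; 15.0: 20, 76

(readings scatter by 2 percentage points)

1. the best flask by amount of L, in percent of the E charged; "all alike" if 1.5 percentage points covers them all (west / south-east / north-east / south / all alike)
2. amount of L at the end, in percent of the E charged, west
3. amount of L at the end, in percent of the E charged, south-east
4. amount of L at the end, in percent of the E charged, north-east
5. amount of L at the end, in percent of the E charged, south



**An odd pair.** In the winter run, the E reading fell by 10 percentage points from 10.0 min to 15.0 min, yet L read 20 % at both times. But at 10.0 min L read more than the 14.0 % of E lost, and each reading scatters by 2 points, so I did not read that pair as a stall. I therefore took the balance from the start at the last reading, where 16.7 % of the E lost was not found as L.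

**The crossing.** I supposed that L is used by a step taking Z, as its making does, so that Z cancels. Making over using is then h times E/L, where h is the hand-over ratio, the ratio L/E at which L is used as fast as it is made; the usual term is a selectivity factor. L/E read 0.263 at the last reading of the winter run, and I took its mean over that run as about half of that. Dividing this mean by the share lost gives h = 0.789, a loose reading from one point at 45 °C.

**The forecast.** It chose south-east, with 24 % for west, 38 % for south-east, 11 % for north-east and 2 % for south, and it noted that “L loss there is possible”.

**My reckoning.** I let the forecast's 38 % stand as the fraction of E reacted in south-east, applied h as read at 45 °C to that hotter flask, and got 27.4 % of L, which is less than the forecast's figure.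

**The result.** The best flask was south-east, with 27.2 % in west, 31.9 % in south-east, 13.2 % in north-east and 1.65 % in south.

    E + Z → L (k = 0.0760 M⁻¹ s⁻¹, Ea = 72.0 kJ mol⁻¹)
    Z + L → X (k = 0.0160 M⁻¹ s⁻¹, Ea = 83.0 kJ mol⁻¹)
    Z ⇌ D (K = 0.270, k = 8.10 × 10⁻⁴ s⁻¹, Ea = 105 kJ mol⁻¹, ΔH = −77.0 kJ mol⁻¹)
    Z → Q (k = 3.50 × 10⁻⁴ s⁻¹, Ea = 116 kJ mol⁻¹)
    Z + L → J (k = 0.0740 M⁻¹ s⁻¹, Ea = 69.0 kJ mol⁻¹)
    (constants at 70 °C)

**Using h.** South-east ended with 52.5 % of its E, so L/E stood at 0.608, below h. From that E, the rule gives 30.2 % of L against the 31.9 % found. The neighbour is west with Z raised to 0.22 M. That neighbour ended with 16.2 % of its E, so L/E stood at 1.54, above h, and with my h making over using is reckoned at 0.511. The neighbour's L was 25.0 %, less than the 27.2 % of west.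

(The numbers in the tables come from a simulation with made-up constants, noise included.)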